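## Analysis of the target

Locants follow dibenzofuran numbering of the tricyclic core. Ring A is the benzene ring C5a–C6–C7–C8–C9–C9a. Ring B is the dihydrofuran O5–C4a–C9b–C9a–C5a. Ring C is the cyclohexanone C1–C2–C3(=O)–C4–C4a–C9b. Ring D is the 20-membered bis-lactam that leaves C9b as an (E)-acrylamide (Cβ′=Cα′–CO–N(a)H), runs through N(a)–(CH2)4–N(b)H–(CH2)3–N(c)H and returns to C8 of ring A as an (E)-cinnamamide.

- There are two stereocentres: the all-carbon quaternary C9b (bonded to C9a, Cβ′, C1 and C4a) and the O-bearing methine C4a. Only the cis ring fusion is possible, so the real problem is the absolute configuration, (4aR,9bS).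
- The feature the route is built on: ring C is a para-substituted phenol ring in a reduced state, with the C3 carbonyl para to C9b. Its two arms, C1–C2 and C4–C4a, differ only in that C4a carries O5 and C1–C2 is saturated.
- The molecule therefore hides a mirror plane. In the 4-aryl-4-alkenylcyclohexa-2,5-dienone (C1=C2 and C4=C4a both present, C5a–OH free) C9b is not a stereocentre. Both stereocentres appear together when one ring alkene is reduced and the other is attacked by O5.
- Once C1–C2 is saturated, ring B can reopen only to a chiral enone, so the configuration is locked. The C1=C2 enone congener, in contrast, would racemise through the dienone.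
- Sensitive groups: the β-aryloxy ketone (retro-oxa-Michael with base), two conjugated amides next to a free secondary amine N(b), and an enolisable ketone.
- The hard parts: a quaternary stereocentre whose four substituents are all carbon; the fixed orientation of the unsymmetrical triamine (four-carbon arm on the C9b acrylamide, three-carbon arm on the cinnamamide); the large ring; and the reduction of one C=C bond out of four that are conjugated to carbonyl groups.

## Retrosynthetic reasoning

**19 to 15.** The O5–C4a bond is cut (oxa-Michael), the C1–C2 bond is returned to an alkene, and the phenol and N(b) are masked again. This gives the achiral macrocyclic dienone 15, with no stereocentre at all. The cut is made here because it is the only one that removes both stereocentres and ring B at once. Forward, an enantioselective conjugate reduction (copper hydride catalysis) must choose one of the two enantiotopic ring alkenes (16, then 17). Acid then frees the phenol and the amine (18), and the phenol closes ring B to give 19. Placing this last means every earlier intermediate is achiral and the two deprotections cost no extra step.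

**15 to 14.** The C8–Cβ bond of the cinnamamide is cut (intramolecular Heck reaction). The aryl–alkenyl bond is chosen because the bromide it needs can be put on ring A late, and because the reaction gives the (E)-alkene directly. It also closes ring D without any amine having to be deprotected selectively.

**14 to 13.** The C8–Br bond is cut (electrophilic bromination para to O5). The halogen cannot be carried through the dissolving-metal step, so it is introduced on the dienone, which has no enolisable position.

**13 to 12.** The C3=O group is traced back to the doubly allylic CH2 of a cyclohexa-1,4-diene (allylic oxidation). The quaternary carbon prevents aromatisation, so the diene is a stable carrier of ring C.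

**12 to 4 and 11.** The Cα′=Cβ′ bond is cut (Horner–Wadsworth–Emmons olefination). This joins the whole triamine arm to the aldehyde 4 in one step and sets the (E)-acrylamide.

**4 to 2 to 1.** The C9b–CHO bond is cut and ring C is rearomatised: Birch reductive formylation of the biaryl 2 through the cyclohexadienyl anion 3. The unsubstituted ring of 2-phenylphenol 1 becomes ring C; its ipso carbon becomes C9b and its para carbon becomes C3. The oxygenated ring stays aromatic and becomes ring A.

**11 to 10 to 9 to 7 to 5 and 6.** The phosphonate 11 is built outwards from diamine 5: acylation with 6, cyanoethylation and carbamate formation at N(b) (through 8), nitrile reduction, acryloylation. The orientation of the triamine is fixed by construction, not by selective acylation of a preformed triamine.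

## Alternatives that were turned down

**Alternative 1:** the textbook route, with the C9a–C9b bond cut by an intramolecular Heck reaction and ring D cut at an amide (late macrolactamisation).
- Forward: the enantioenriched aryl cyclohexenyl ether A1 undergoes 5-exo Heck cyclisation to the cis-fused tricycle A2, passing the C4a configuration on to C9b.
- Why not:
  - β-Hydride elimination leaves a C1=C2 alkene in A2, which would then have to be hydrogenated next to the acrylate on C9b.
  - The C4a stereocentre has to be bought first by a separate asymmetric step.
  - The ketone must travel as a ketal, because the β-aryloxy ketone eliminates.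
  - The lactamisation needs three differentiated nitrogens.
  - The estimate is 15 or more steps, and the latent symmetry is not used.

**Alternative 2:** the biomimetic route, with C9a–C9b and O5–C4a both cut by oxidative para–ortho phenol coupling.
- Forward: the bis(4-hydroxycinnamoyl) triamine A3 is oxidised to the racemic enone A4, followed by conjugate reduction.
- Why not:
  - 4-Hydroxycinnamoyl radicals couple mainly through the side-chain β-carbon, not the ring carbon para to oxygen.
  - Nothing decides which of the two phenols becomes ring C, so both orientations of the triamine would form.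
  - The free amine N(b) is oxidised.
  - Closure of a 20-membered ring by radical coupling competes with oligomerisation.
  - A4 is racemic and racemises further through the dienone.

**Alternative 3:** ring C built by a catalytic asymmetric Diels–Alder reaction (C1–C2 and C4a–C9b cut).
- Forward: the α-aryl acrolein A5 reacts with an aminosiloxy diene under a chiral catalyst to give, after elimination, the enone aldehyde A6. Olefination, phenol release and macrocyclisation follow.
- Why not:
  - A5 needs three to four steps and polymerises easily.
  - α-Aryl acroleins lie outside the well-documented α-alkyl range of this reaction.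
  - The stereocentre made first must then survive six further operations, including a hot Heck macrocyclisation on a base-labile β-aryloxy ketone.
  - A6 with a free phenol would close to a lactol.
  - The route is two to three steps longer and does not merge the deprotections with the ring closure.

Key step: step 11

Remarks:
- Compounds 1, 5 and 6 are taken as commercial.
- The sense of induction in step 11 is fixed by the ligand antipode. (R)-DTBM-SEGPHOS is written; if it delivers the (4aS,9bR) series, the (S)-ligand is used instead.

## Route

Step 1
Reactants: 1 2-phenylphenol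
Product: 2 2-(methoxymethoxy)biphenyl
Conditions: NaH (1.2 equiv), THF, 0 °C; MOMCl (1.1 equiv), 0 °C to rt
Reagents that add atoms: chloromethyl methyl ether, COCCl
Why: O-Alkylation of the sodium phenoxide (Williamson type); the acetal survives dissolving metal, base, oxidation, bromination and palladium catalysis and falls in the same acid step as the carbamate in step 11.

Step 2
Reactants: 2 2-(methoxymethoxy)biphenyl
Product: 4 1-[2-(methoxymethoxy)phenyl]cyclohexa-2,5-diene-1-carbaldehyde, via lithium cyclohexadienide 3 (not isolated)
Conditions: Li (2.2 equiv), NH3(l)/THF, −78 °C; then DMF (4 equiv), −78 °C; sat. aq. NH4Cl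
Reagents that add atoms: N,N-dimethylformamide, CN(C)C=O
Why: Birch reduction of a biaryl: the ring without the donor oxygen takes up the electrons, ammonia protonates its para carbon (future C3), and the cyclohexadienyl anion 3 is trapped at its central benzylic carbon (future C9b) as in Birch reductive alkylation of biphenyls, here by a formamide whose tetrahedral adduct releases the aldehyde only on work-up. This dearomatisation turns the flat phenyl ring into ring C with its quaternary carbon.

Step 3
Reactants: 5 butane-1,4-diamine; 6 triethyl phosphonoacetate
Product: 7 diethyl {2-[(4-aminobutyl)amino]-2-oxoethyl}phosphonate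
Conditions: 5 (6 equiv), neat, 50 °C; excess 5 distilled off in vacuo
Reagents that add atoms: none
Why: Aminolysis of the activated ethyl ester by a primary amine; the large excess of diamine holds the reaction at monoacylation and places the phosphonoacetyl group on the four-carbon arm.

Step 4
Reactants: 7 diethyl {2-[(4-aminobutyl)amino]-2-oxoethyl}phosphonate
Product: 9 tert-butyl N-(2-cyanoethyl)-N-{4-[2-(diethoxyphosphoryl)acetamido]butyl}carbamate, via cyanoethylated amine 8 (not isolated)
Conditions: acrylonitrile (1.05 equiv), MeOH, 0 °C to rt; then Boc2O (1.2 equiv), Et3N (cat.), rt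
Reagents that add atoms: acrylonitrile, C=CC#N; di-tert-butyl dicarbonate, CC(C)(C)OC(=O)OC(=O)OC(C)(C)C
Why: Aza-Michael addition of the primary amine stops at monoaddition with one equivalent of acceptor; the new secondary amine N(b) is capped as its tert-butyl carbamate in the same flask.

Step 5
Reactants: 9 tert-butyl N-(2-cyanoethyl)-N-{4-[2-(diethoxyphosphoryl)acetamido]butyl}carbamate
Product: 10 tert-butyl N-(3-aminopropyl)-N-{4-[2-(diethoxyphosphoryl)acetamido]butyl}carbamate
Conditions: H2 (4 bar), Raney Ni, 7 M NH3 in MeOH, rt
Reagents that add atoms: none
Why: Catalytic hydrogenation of the nitrile to the primary amine; ammonia suppresses secondary-amine formation, and carbamate, amide and phosphonate are inert.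

Step 6
Reactants: 10 tert-butyl N-(3-aminopropyl)-N-{4-[2-(diethoxyphosphoryl)acetamido]butyl}carbamate
Product: 11 tert-butyl N-[3-(acryloylamino)propyl]-N-{4-[2-(diethoxyphosphoryl)acetamido]butyl}carbamate
Conditions: acryloyl chloride (1.05 equiv), CH2Cl2/sat. aq. NaHCO3, 0 °C
Reagents that add atoms: acryloyl chloride, C=CC(=O)Cl
Why: Schotten–Baumann acylation of the only free amine gives the terminal acrylamide that later serves as the Heck acceptor on the three-carbon arm.

Step 7
Reactants: 4 1-[2-(methoxymethoxy)phenyl]cyclohexa-2,5-diene-1-carbaldehyde; 11 tert-butyl N-[3-(acryloylamino)propyl]-N-{4-[2-(diethoxyphosphoryl)acetamido]butyl}carbamate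
Product: 12 tert-butyl N-[3-(acryloylamino)propyl]-N-{4-[(2E)-3-{1-[2-(methoxymethoxy)phenyl]cyclohexa-2,5-dien-1-yl}prop-2-enamido]butyl}carbamate
Conditions: LiCl (3 equiv), DBU (2 equiv), MeCN, 0 °C to rt
Reagents that add atoms: none
Why: Horner–Wadsworth–Emmons olefination under Masamune–Roush conditions; the non-enolisable α-quaternary aldehyde can react only at its carbonyl group and the stabilised phosphonoacetamide anion gives the (E)-enamide. The step joins the two fragments and removes the aldehyde C–H before the oxidation.

Step 8
Reactants: 12 the diene of step 7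
Product: 13 tert-butyl N-[3-(acryloylamino)propyl]-N-{4-[(2E)-3-{1-[2-(methoxymethoxy)phenyl]-4-oxocyclohexa-2,5-dien-1-yl}prop-2-enamido]butyl}carbamate
Conditions: Rh2(cap)4 (1 mol%; cap = caprolactamate), t-BuOOH (70% aq., 5 equiv), K2CO3 (0.5 equiv), CH2Cl2, rt
Reagents that add atoms: tert-butyl hydroperoxide, CC(C)(C)OO
Why: Allylic C–H oxidation by tert-butylperoxyl radicals from the dirhodium caprolactamate catalyst; the doubly allylic C3–H bonds are by far the weakest in the molecule. The quaternary carbon blocks aromatisation and shields the dienyl termini, so the cross-conjugated dienone should form.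

Step 9
Reactants: 13 the dienone of step 8
Product: 14 tert-butyl N-[3-(acryloylamino)propyl]-N-{4-[(2E)-3-{1-[5-bromo-2-(methoxymethoxy)phenyl]-4-oxocyclohexa-2,5-dien-1-yl}prop-2-enamido]butyl}carbamate
Conditions: NBS (1.05 equiv), MeCN, 0 °C to rt, dark
Reagents that add atoms: N-bromosuccinimide, O=C1CCC(=O)N1Br
Why: Electrophilic aromatic bromination directed para to the acetal oxygen (C8); the dienone has no enolisable α-hydrogen and the electron-poor enamides are not attacked.

Step 10
Reactants: 14 the aryl bromide of step 9
Product: 15 macrocyclic dienone: ring D closed with both enamides (E); ring C a cyclohexa-2,5-dien-4-one attached through C9b; C5a–OMOM; N(b)–Boc; achiral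
Conditions: Pd2(dba)3 (5 mol%), [HP(t-Bu)3]BF4 (12 mol%), Cy2NMe (3 equiv), 1,4-dioxane, 1 mM (syringe pump), 60 °C
Reagents that add atoms: none
Why: Intramolecular Mizoroki–Heck reaction at high dilution: oxidative addition of C8–Br to zerovalent palladium, insertion at the unsubstituted terminus of the acrylamide and syn β-hydride elimination give the (E)-cinnamamide and close the 20-membered ring D. The 1,2-disubstituted enamide and the dienone alkenes insert far more slowly.

Step 11
Reactants: 15 the macrocyclic dienone of step 10
Product: 19 target CNP0415009.1 with (4aR,9bS) configuration, via silyl dienol ether 16 (not isolated), via protected enone 17 (not isolated), via phenol enone 18 (not isolated)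
Conditions: Cu(OAc)2 (5 mol%), (R)-DTBM-SEGPHOS (5.5 mol%), (EtO)2MeSiH (2.0 equiv), THF/toluene, −40 to −20 °C; then 3 M HCl in MeOH, 0 °C to rt; then aq. NaHCO3
Reagents that add atoms: none
Why: The bisphosphine copper hydride adds to one of the two enantiotopic ring alkenes of 15, hydride to C1 and copper to the C3 oxygen, and σ-bond metathesis with the silane releases silyl dienol ether 16 and regenerates the hydride. Because 16 is no longer a Michael acceptor, reduction should stop after one alkene. The closest known reaction type is the copper hydride catalysed enantioselective conjugate reduction of cyclic enones in its desymmetrising form on 4,4-disubstituted cyclohexa-2,5-dienones. Methanolic HCl then protonates C2 (enone 17), cleaves the MOM acetal and the carbamate (18), and the C5a phenol closes ring B by 5-exo-trig oxa-Michael addition to C4a. C9b is set by the catalyst: the hydride should approach a ring alkene from the face flanked by the slim alkenyl arm, not the ortho-substituted aryl group, and the enantioface preference of the ligand then decides which alkene is reduced. C4a is set by the substrate: the tether O5–C5a–C9a can reach C4a only from the face that carries the aryl group, so the cis fusion and hence (4aR) follow from (9bS). The step needs the dienone to react before the two secondary enamides, which are much poorer hydride acceptors, and needs the phenol to add to the ketone-activated ring alkene and not to the acrylamide, which the higher electrophilicity and the stability of the fused β-aryloxy ketone secure. With C1–C2 saturated, reopening of ring B can no longer pass through a symmetric dienone, so the configuration is fixed.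

## Compound list

1 | 2-phenylphenol | Oc1ccccc1-c1ccccc1 | starting material
2 | 2-(methoxymethoxy)biphenyl | COCOc1ccccc1-c1ccccc1 | intermediate
3 | lithium 1-[2-(methoxymethoxy)phenyl]cyclohexa-2,5-dien-1-ide | [Li+].COCOc1ccccc1[C-]1C=CCC=C1 | intermediate
4 | 1-[2-(methoxymethoxy)phenyl]cyclohexa-2,5-diene-1-carbaldehyde | COCOc1ccccc1C1(C=O)C=CCC=C1 | intermediate
5 | butane-1,4-diamine | NCCCCN | starting material
6 | triethyl phosphonoacetate | CCOC(=O)CP(=O)(OCC)OCC | starting material
7 | diethyl {2-[(4-aminobutyl)amino]-2-oxoethyl}phosphonate | CCOP(=O)(OCC)CC(=O)NCCCCN | intermediate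
8 | diethyl [2-({4-[(2-cyanoethyl)amino]butyl}amino)-2-oxoethyl]phosphonate | CCOP(=O)(OCC)CC(=O)NCCCCNCCC#N | intermediate
9 | tert-butyl N-(2-cyanoethyl)-N-{4-[2-(diethoxyphosphoryl)acetamido]butyl}carbamate | CCOP(=O)(OCC)CC(=O)NCCCCN(CCC#N)C(=O)OC(C)(C)C | intermediate
10 | tert-butyl N-(3-aminopropyl)-N-{4-[2-(diethoxyphosphoryl)acetamido]butyl}carbamate | CCOP(=O)(OCC)CC(=O)NCCCCN(CCCN)C(=O)OC(C)(C)C | intermediate
11 | tert-butyl N-[3-(acryloylamino)propyl]-N-{4-[2-(diethoxyphosphoryl)acetamido]butyl}carbamate | CCOP(=O)(OCC)CC(=O)NCCCCN(CCCNC(=O)C=C)C(=O)OC(C)(C)C | intermediate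
12 | tert-butyl N-[3-(acryloylamino)propyl]-N-{4-[(2E)-3-{1-[2-(methoxymethoxy)phenyl]cyclohexa-2,5-dien-1-yl}prop-2-enamido]butyl}carbamate | COCOc1ccccc1C1(/C=C/C(=O)NCCCCN(CCCNC(=O)C=C)C(=O)OC(C)(C)C)C=CCC=C1 | intermediate
13 | tert-butyl N-[3-(acryloylamino)propyl]-N-{4-[(2E)-3-{1-[2-(methoxymethoxy)phenyl]-4-oxocyclohexa-2,5-dien-1-yl}prop-2-enamido]butyl}carbamate | COCOc1ccccc1C1(/C=C/C(=O)NCCCCN(CCCNC(=O)C=C)C(=O)OC(C)(C)C)C=CC(=O)C=C1 | intermediate
14 | tert-butyl N-[3-(acryloylamino)propyl]-N-{4-[(2E)-3-{1-[5-bromo-2-(methoxymethoxy)phenyl]-4-oxocyclohexa-2,5-dien-1-yl}prop-2-enamido]butyl}carbamate | COCOc1ccc(Br)cc1C1(/C=C/C(=O)NCCCCN(CCCNC(=O)C=C)C(=O)OC(C)(C)C)C=CC(=O)C=C1 | intermediate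
15 | achiral macrocyclic dienone (ring D closed, both enamides E; ring C as cyclohexa-2,5-dien-4-one on C9b; C5a–OMOM; N(b)–Boc) | O=C1C=CC2(C=C1)/C=C/C(=O)NCCCCN(C(=O)OC(C)(C)C)CCCNC(=O)/C=C/c1ccc(OCOC)c2c1 | intermediate
16 | (9bS)-silyl dienol ether (C1 saturated; C2=C3 and C4=C4a; C3–O–SiMe(OEt)2; C5a–OMOM; N(b)–Boc) | CCO[Si](C)(OCC)OC1=CC[C@]2(C=C1)/C=C/C(=O)NCCCCN(C(=O)OC(C)(C)C)CCCNC(=O)/C=C/c1ccc(OCOC)c2c1 | intermediate
17 | (9bS)-macrocyclic enone (C1–C2 saturated; C4=C4a–C3=O; C5a–OMOM; N(b)–Boc) | O=C1CC[C@]2(C=C1)/C=C/C(=O)NCCCCN(C(=O)OC(C)(C)C)CCCNC(=O)/C=C/c1ccc(OCOC)c2c1 | intermediate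
18 | (9bS)-macrocyclic enone with free C5a–OH and free N(b)–H | O=C1CC[C@]2(C=C1)/C=C/C(=O)NCCCCNCCCNC(=O)/C=C/c1ccc(O)c2c1 | intermediate
19 | CNP0415009.1, (4aR,9bS)-configured cis-fused keto bis-lactam (rings A to D) | O=C1CC[C@]23/C=C/C(=O)NCCCCNCCCNC(=O)/C=C/c4ccc(c2c4)O[C@@H]3C1 | target

## Step count and risk

Total step count: 11 (7 on the main line, 4 for fragment 11).
Longest linear sequence: 9 steps (steps 3 to 11, from 5 and 6).

**Step 11 (key step).**
- What may go wrong: insufficient discrimination between the two enantiotopic ring alkenes, because the substrate is a macrocycle and the reaction type is established on simple 4-aryl-4-alkyl dienones. There may also be over-reduction if an amide N–H protonates the copper enolate and the freed enone re-enters the cycle. The free amine N(b) may add to the enone in competition with the phenol, although the 5-exo closure should be much faster.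
- Fallback: from 14, the same copper hydride desymmetrisation is run on the acyclic dienone, with a buffered methanolic work-up (K2CO3, MeOH) that cleaves only the silyl enol ether. This gives the acyclic (S)-enone F1. The Heck macrocyclisation of step 10 is then applied to F1 and returns to the route at 17, from which methanolic HCl gives 19 as in step 11.

**Step 2.**
- What may go wrong: protonation of the cyclohexadienyl anion in place of formylation, or base-induced isomerisation to the conjugated diene in ammonia. Both arise because a formamide is a slower electrophile than the alkyl halides normally used.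
- Fallback: from 2, plain Birch reduction with t-BuOH as proton source gives 1-(cyclohexa-2,5-dien-1-yl)-2-(methoxymethoxy)benzene F2. Its doubly allylic benzylic C–H is removed with s-BuLi/TMEDA in THF at −78 °C and the anion is formylated with DMF, returning at 4.

**Step 10.**
- What may go wrong: intermolecular Heck coupling (oligomerisation) outrunning the closure of a 20-membered ring, and slow oxidative addition of the electron-rich aryl bromide.
- Fallback: from 14, Suzuki–Miyaura vinylation (potassium vinyltrifluoroborate, PdCl2(dppf), K2CO3) gives the styrene F3. Ring-closing metathesis between the styrene and the terminal acrylamide (second-generation Hoveyda–Grubbs catalyst, 1 mM, toluene, 60 °C) forms the same (E)-cinnamamide and returns at 15.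

**Step 8.**
- What may go wrong: loss of chemoselectivity in the radical chain, with addition of peroxyl radicals to the terminal acrylamide or hydrogen abstraction next to nitrogen.
- Fallback: from 12, a non-radical ene and [2,3]-sigmatropic hydroxylation (SeO2 cat., t-BuOOH, CH2Cl2) gives the doubly allylic alcohol F4. MnO2 then oxidises it to the dienone, returning at 13.

## Further compounds

F1 | step 11 | tert-butyl N-[3-(acryloylamino)propyl]-N-{4-[(2E)-3-{(1S)-1-[5-bromo-2-(methoxymethoxy)phenyl]-4-oxocyclohex-2-en-1-yl}prop-2-enamido]butyl}carbamate | O=C1CC[C@](C=C1)(/C=C/C(=O)NCCCCN(CCCNC(=O)C=C)C(=O)OC(C)(C)C)c1cc(Br)ccc1OCOC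
F2 | step 2 | 1-(cyclohexa-2,5-dien-1-yl)-2-(methoxymethoxy)benzene | COCOc1ccccc1C1C=CCC=C1
F3 | step 10 | tert-butyl N-[3-(acryloylamino)propyl]-N-{4-[(2E)-3-{1-[5-ethenyl-2-(methoxymethoxy)phenyl]-4-oxocyclohexa-2,5-dien-1-yl}prop-2-enamido]butyl}carbamate | COCOc1ccc(C=C)cc1C1(/C=C/C(=O)NCCCCN(CCCNC(=O)C=C)C(=O)OC(C)(C)C)C=CC(=O)C=C1
F4 | step 8 | tert-butyl N-[3-(acryloylamino)propyl]-N-{4-[(2E)-3-{4-hydroxy-1-[2-(methoxymethoxy)phenyl]cyclohexa-2,5-dien-1-yl}prop-2-enamido]butyl}carbamate | COCOc1ccccc1C1(/C=C/C(=O)NCCCCN(CCCNC(=O)C=C)C(=O)OC(C)(C)C)C=CC(O)C=C1
A1 | alternative 1 | methyl (2E)-3-[(7R)-7-(4-bromo-2-iodophenoxy)-1,4-dioxaspiro[4.5]dec-8-en-8-yl]prop-2-enoate | O(c1ccc(Br)cc1I)[C@@H]1CC2(OCCO2)CC=C1/C=C/C(=O)OC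
A2 | alternative 1 | methyl (2E)-3-[(4aR,9bS)-8-bromo-3,3-(ethylenedioxy)-4,4a-dihydrodibenzofuran-9b(3H)-yl]prop-2-enoate (C1=C2 alkene) | C1=C[C@]2(/C=C/C(=O)OC)c3cc(Br)ccc3O[C@@H]2CC14OCCO4
A3 | alternative 2 | bis[(E)-4-hydroxycinnamoyl] derivative of the triamine (both terminal nitrogens acylated) | O=C(/C=C/c1ccc(O)cc1)NCCCCNCCCNC(=O)/C=C/c1ccc(O)cc1
A4 | alternative 2 | racemic 1,2-didehydro congener of the target (ring C enone) | O=C1C=CC23/C=C/C(=O)NCCCCNCCCNC(=O)/C=C/c4ccc(c2c4)OC3C1
A5 | alternative 3 | 2-[5-bromo-2-(methoxymethoxy)phenyl]prop-2-enal | C=C(C=O)c1cc(Br)ccc1OCOC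
A6 | alternative 3 | (1R)-1-[5-bromo-2-(methoxymethoxy)phenyl]-4-oxocyclohex-2-ene-1-carbaldehyde | O=C1CC[C@@](C=O)(C=C1)c1cc(Br)ccc1OCOC
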